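**Plan**
- **Cuts:** first the O6 acetate and O7 isobutyrate, then C12–C13 (Heck) and C11=C12 (Wittig) back to a C11 ester. Next come C8–C9 of ring B, then C6–C7, and finally C5–C6 and C9–C10 on ring A.
- **Enabling feature:** in ring B (C5–C6–C7–C8–C9–C10) the tertiary carbinol C8 (CH3, OH) adjoins the quaternary C9 (CH3, C11). With C11 as an ester this pair is a β-hydroxy ester whose 8-OH and C11 are cis (both β), which is the retron of an aldol between a C9 ester enolate and a C8 methyl ketone. Hydride addition to a C9(=C20H2) acrylate frees that enolate without touching the more acidic ketone.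
- **Forward order:** ring A comes from (S)-carvone by two Mukaiyama additions, excision of the isopropenyl group, and conversion of the C4 ketone into C3=C4–CH3. The C7–C8–C17 unit is joined at C6 and oxidised to the methyl ketone, ring B then closes, and the butenolide is attached last.
- **Stereochemistry:** the carvone centre sets C10 and C10 sets C5. The borane derived from (+)-α-pinene sets C6 and C7. C5, C6, C7 and C10 together set C8 and C9 in the ring closure.

Key step: step 13

Remark: clerodane numbering is used for all intermediates (C18 on C4, C19 on C5, C17 on C8, C20 on C9; α/β refer to the drawing with H-10 β). The copper enolate is assumed to exchange between its O- and C-bound forms faster than it cyclises, so its initial geometry is not decisive.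

Step 1
Reactants: 1 (S)-(+)-carvone; 2 tert-butyl[(1-methoxyethenyl)oxy]dimethylsilane
Product: 3 methyl 2-[(1R,5S)-3-(tert-butyldimethylsilyloxy)-2-methyl-5-(prop-1-en-2-yl)cyclohex-2-en-1-yl]acetate (C10 side chain α, C2 isopropenyl β)
Conditions: Ph3CSbCl6 (5 mol %), CH2Cl2, −78 °C
Reagents that add atoms: none
Why: Mukaiyama–Michael addition: the trityl salt activates the enone, the ketene acetal attacks C10 axially on the face opposite the C2 isopropenyl group (this sets C10), and silyl transfer stores the enolate regiospecifically as the C4=C5 silyl enol ether.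

Step 2
Reactants: 3 silyl enol ether
Product: 4 methyl 2-[(1R,2S,5S)-2-(dimethoxymethyl)-2-methyl-3-oxo-5-(prop-1-en-2-yl)cyclohexyl]acetate
Conditions: HC(OMe)3, TMSOTf (20 mol %), CH2Cl2, −78 → −40 °C
Reagents that add atoms: trimethyl orthoformate, COC(OC)OC
Why: Mukaiyama-type alkylation of a silyl enol ether by the dimethoxycarbenium ion: the small electrophile enters C5 antiparallel to the pseudoaxial C10 side chain, so the quaternary centre forms with C6 β (trans to C9) and C19 α, C6 arrives at the aldehyde level, and the far less nucleophilic isopropenyl group is left alone.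

Step 3
Reactants: 4 isopropenyl keto acetal
Product: 6 methyl 2-[(1R,2S)-2-(dimethoxymethyl)-2-methyl-3-oxocyclohexyl]acetate, via methoxy hydroperoxide 5 (not isolated)
Conditions: O3, MeOH, −78 °C; then FeSO4·7H2O, PhSH, −78 °C → rt
Reagents that add atoms: none
Why: Hydrodealkenylation (ozonolysis, then reductive fragmentation): ozone in methanol turns the only alkene into 5, divalent iron cleaves the O–O bond, the alkoxyl radical loses methyl acetate by β-scission, and the secondary C2 radical takes hydrogen from the thiol, so the control element is erased while C5, C10, ketone, ester and acetal stay untouched.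

Step 4
Reactants: 6 keto acetal ester
Product: 7 methyl 2-[(1R,2R)-2-(dimethoxymethyl)-2-methyl-3-(trifluoromethylsulfonyloxy)cyclohex-3-en-1-yl]acetate
Conditions: KN(SiMe3)2, THF, −78 °C; PhNTf2, −78 → 0 °C
Reagents that add atoms: N-phenylbis(trifluoromethanesulfonimide), O=S(=O)(N(c1ccccc1)S(=O)(=O)C(F)(F)F)C(F)(F)F
Why: Kinetic enolisation and O-triflation: C5 is quaternary, so the ketone can enolise only towards C3, and the ketone is deprotonated in preference to the less acidic ester.

Step 5
Reactants: 7 enol triflate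
Product: 8 methyl 2-[(1R,2R)-2-(dimethoxymethyl)-2,3-dimethylcyclohex-3-en-1-yl]acetate
Conditions: MeZnCl, Pd(PPh3)4 (5 mol %), THF, 50 °C
Reagents that add atoms: methylzinc chloride, C[Zn]Cl
Why: Negishi coupling of an enol triflate: zerovalent palladium inserts into the C4–O bond and methyl transfer from zinc places C18 on C4 with the alkene fixed at C3=C4, and the ester and acetal tolerate the organozinc reagent.

Step 6
Reactants: 8 ester acetal
Product: 9 methyl 3-(dimethylamino)-2-[(1R,2R)-2-(dimethoxymethyl)-2,3-dimethylcyclohex-3-en-1-yl]propanoate (both C9 epimers)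
Conditions: LiN(iPr)2, THF, −78 °C; (CH2=NMe2)I, −78 °C → rt
Reagents that add atoms: dimethylmethylideneammonium iodide, C=[N+](C)C.[I-]
Why: Mannich reaction of the lithium ester enolate with the preformed iminium salt brings in C20, and the new C9 centre is of no consequence because it becomes trigonal in the next step.

Step 7
Reactants: 9 Mannich base
Product: 11 methyl 2-[(1S,2R)-2-(dimethoxymethyl)-2,3-dimethylcyclohex-3-en-1-yl]prop-2-enoate, via ammonium iodide 10 (not isolated)
Conditions: MeI, MeOH, rt; then DBU, CH2Cl2, rt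
Reagents that add atoms: none
Why: Exhaustive methylation followed by Hofmann-type E1cB loss of trimethylamine from the β-ammonio ester gives the α-substituted acrylate without touching C10.

Step 8
Reactants: 11 acrylate acetal
Product: 12 methyl 2-[(1S,2R)-2-formyl-2,3-dimethylcyclohex-3-en-1-yl]prop-2-enoate
Conditions: 1 M HCl, THF, rt
Reagents that add atoms: water, O
Why: Acid-catalysed acetal hydrolysis; the aldehyde has no α-hydrogen, so neither epimerisation nor conjugation with C3=C4 is possible.

Step 9
Reactants: 13 4-methoxyphenol; 14 allyl bromide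
Product: 15 1-methoxy-4-(prop-2-en-1-yloxy)benzene
Conditions: K2CO3, acetone, reflux
Reagents that add atoms: none
Why: Williamson ether synthesis of a phenoxide with a primary allylic bromide.

Step 10
Reactants: 12 aldehyde acrylate; 15 allyl 4-methoxyphenyl ether
Product: 18 methyl 2-{(1S,2R)-2-[(1R,2R)-1-hydroxy-2-(4-methoxyphenoxy)but-3-en-1-yl]-2,3-dimethylcyclohex-3-en-1-yl}prop-2-enoate (6α-OH and 7β-OAr), via allylborane 16 (not isolated), via borinate ester 17 (not isolated)
Conditions: 15, s-BuLi, THF, −78 °C; (−)-Ipc2BOMe; BF3·OEt2; 12, −78 °C → rt; HOCH2CH2NH2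
Reagents that add atoms: none
Why: Brown γ-alkoxyallylboration: 16 reacts through a chair Zimmerman–Traxler transition state, so its (Z) geometry gives the syn C6/C7 pair and the isopinocampheyl groups derived from (+)-α-pinene direct attack to the Si face of the aldehyde (6R,7R), overriding the bias of C5, and the non-oxidative release of 18 from 17 with ethanolamine spares the acrylate.

Step 11
Reactants: 18 homoallylic alcohol
Product: 19 6-O-tert-butyldimethylsilyl ether of 18
Conditions: TBSOTf, 2,6-lutidine, CH2Cl2, −78 → 0 °C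
Reagents that add atoms: tert-butyldimethylsilyl triflate, CC(C)(C)[Si](C)(C)OS(=O)(=O)C(F)(F)F
Why: Silylation of the hindered neopentyl-type secondary alcohol with the silyl triflate; done at once, it removes the hydroxyl that could lactonise onto C11 or add to C20.

Step 12
Reactants: 19 vinyl silyl ether
Product: 20 methyl 2-{(1S,2R)-2-[(1R,2S)-1-(tert-butyldimethylsilyloxy)-2-(4-methoxyphenoxy)-3-oxobutyl]-2,3-dimethylcyclohex-3-en-1-yl}prop-2-enoate (ring-A keto-acrylate)
Conditions: PdCl2(quinox) (5 mol %; quinox = 2-(4,5-dihydrooxazol-2-yl)quinoline), AgSbF6 (12 mol %), aq. t-BuOOH, CH2Cl2, 0 °C → rt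
Reagents that add atoms: tert-butyl hydroperoxide, CC(C)(C)OO
Why: Catalyst-controlled Tsuji–Wacker oxidation by cationic divalent palladium, which gives methyl ketones from protected allylic alcohols; only the monosubstituted alkene reacts, the acrylate and the trisubstituted C3=C4 alkene remain, and the neutral medium keeps C7 intact.

Step 13
Reactants: 20 ring-A keto-acrylate
Product: 23 methyl 6α-(tert-butyldimethylsilyloxy)-8β-hydroxy-7β-(4-methoxyphenoxy)-12,13,14,15,16-pentanorclerod-3-en-11-oate (trans-decalin; 5α-CH3 10β-H 8α-CH3 9α-CH3 9β-CO2Me), via copper enolate 21 (not isolated), via copper aldolate 22 (not isolated)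
Conditions: [(Ph3P)CuH]6 (0.3 equiv), degassed toluene, −40 → 0 °C; cold aq. NH4Cl
Reagents that add atoms: none
Why: Hydrocupration of the electron-poor C9=C20 alkene, the only conjugate acceptor present, turns C20 into a methyl group and C9 into the carbon of copper ester enolate 21, which adds to the C8 methyl ketone to give aldolate 22; this is the copper hydride reductive aldol cyclisation known for keto-enoates and keto-enones. Ring B closes in a 6-(enolexo)-exo-trig mode through the one chair allowed by the trans C5–C6 and C10–C9 bonds on ring A, with O6 and O7 equatorial. At C9 the C11(OMe)(OCu) terminus of the tetrasubstituted enolate can only lie next to H-10, because eclipsing it with quaternary C5 would cost severe A(1,3) strain, so C11 ends equatorial (β) and the small new methyl takes the axial α site beside C19. At C8 copper bridges the enolate and ketone oxygens, the poorly chelating but strongly polar aryloxy group on C7 stands anti to the incoming C9 (polar Felkin–Anh) and C17 avoids the axial site, which together place O8 axial, β and cis to C11. The step needs selectivity for the acrylate over the ketone and the C3=C4 alkene, which phosphine-ligated monovalent copper hydride provides, and it needs ring closure to outrun proton transfer from the ketone α-positions, which the aprotic medium, low temperature and six-membered closure favour. The cold quench keeps 22 from retro-aldol cleavage.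

Step 14
Reactants: 23 β-hydroxy ester
Product: 24 8-O-triethylsilyl ether of 23
Conditions: TESOTf, 2,6-lutidine, CH2Cl2, 0 °C → rt
Reagents that add atoms: triethylsilyl triflate, CC[Si](CC)(CC)OS(=O)(=O)C(F)(F)F
Why: Silylation of the tertiary axial alcohol with a reactive silyl triflate blocks retro-aldol cleavage in the basic steps that follow.

Step 15
Reactants: 24 silylated ester
Product: 25 6α-(tert-butyldimethylsilyloxy)-7β-(4-methoxyphenoxy)-8β-(triethylsilyloxy)-12,13,14,15,16-pentanorclerod-3-en-11-ol
Conditions: iBu2AlH (excess), CH2Cl2, −78 → 0 °C; aq. potassium sodium tartrate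
Reagents that add atoms: none
Why: Hydride reduction of the equatorial methyl ester; the aryl ether, silyl ethers and alkene are inert, and the cold aluminium alkoxide should not trigger silyl migration from O8.

Step 16
Reactants: 25 primary alcohol
Product: 26 the corresponding C11 aldehyde
Conditions: Dess–Martin periodinane, pyridine, CH2Cl2, rt
Reagents that add atoms: none
Why: Dess–Martin oxidation of a neopentyl primary alcohol under buffered conditions; the aldehyde has no α-hydrogen.

Step 17
Reactants: 26 aldehyde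
Product: 27 6α-(tert-butyldimethylsilyloxy)-7β-(4-methoxyphenoxy)-8β-(triethylsilyloxy)-13,14,15,16-tetranorcleroda-3,11-diene
Conditions: Ph3PCH3Br, KOt-Bu, THF, 0 °C; 26, 0 °C → reflux
Reagents that add atoms: methyltriphenylphosphonium bromide, C[P+](c1ccccc1)(c1ccccc1)c1ccccc1.[Br-]
Why: Wittig methylenation with the small non-stabilised ylide, the standard answer to a hindered non-enolisable aldehyde.

Step 18
Reactants: 27 vinyl decalin; 28 4-bromofuran-2(5H)-one
Product: 29 6α-(tert-butyldimethylsilyloxy)-7β-(4-methoxyphenoxy)-8β-(triethylsilyloxy)cleroda-3,11E,13-trien-15,16-olide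
Conditions: Pd(OAc)2 (10 mol %), Bu4NCl, NaHCO3, DMF, 70 °C
Reagents that add atoms: none
Why: Heck reaction: oxidative addition of the vinylic bromide, insertion at the open terminus C12 of the only monosubstituted alkene and syn β-hydride elimination give the (E)-C11=C12 diene, and because C9 is quaternary the double bond cannot migrate.

Step 19
Reactants: 29 aryl ether
Product: 30 7β-alcohol (6α-OTBS and 8β-OTES retained)
Conditions: (NH4)2Ce(NO3)6, MeCN/H2O 4:1, 0 °C
Reagents that add atoms: none
Why: Oxidative dearylation of a 4-methoxyphenyl ether by tetravalent cerium (water attacks the oxidised ring and quinone leaves); the C7–O bond is never broken, so C7 keeps its configuration, and the silyl group on O8 prevents glycol cleavage.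

Step 20
Reactants: 30 7β-alcohol
Product: 31 7β-isobutyrate
Conditions: i-PrCOCl, pyridine, DMAP, CH2Cl2, 0 → 40 °C
Reagents that add atoms: isobutyryl chloride, CC(C)C(=O)Cl
Why: DMAP-catalysed acylation of the only free hydroxyl group.

Step 21
Reactants: 31 bis-silyl ether
Product: 32 6α,8β-dihydroxy-7β-isobutyryloxycleroda-3,11E,13-trien-15,16-olide
Conditions: HF·pyridine, THF, 0 °C → rt
Reagents that add atoms: none
Why: Fluoride desilylation in an acidic medium, preferred to basic fluoride sources so that the isobutyrate does not migrate and the butenolide is not deprotonated.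

Step 22
Reactants: 32 diol
Product: 33 (5R,6R,7S,8R,9R,10S)-6-acetoxy-8-hydroxy-7-isobutyryloxycleroda-3,11E,13-trien-15,16-olide (CNP0207114.1)
Conditions: Ac2O, pyridine, DMAP (cat.), CH2Cl2, 0 °C
Reagents that add atoms: acetic anhydride, CC(=O)OC(C)=O
Why: Selective acetylation: the secondary equatorial 6-OH reacts, whereas the tertiary axial 8-OH next to quaternary C9 does not under these mild conditions.

**Compound list**
1 | (S)-(+)-carvone | CC1=CC[C@@H](CC1=O)C(C)=C | starting material
2 | tert-butyl[(1-methoxyethenyl)oxy]dimethylsilane | C=C(OC)O[Si](C)(C)C(C)(C)C | starting material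
3 | silyl enol ether, C10 side chain α, C2 isopropenyl β | COC(=O)C[C@H]1C[C@H](C(C)=C)CC(O[Si](C)(C)C(C)(C)C)=C1C | intermediate
4 | isopropenyl keto acetal, C5 quaternary (C6 β, C19 α) | COC(=O)C[C@H]1C[C@H](C(C)=C)CC(=O)[C@]1(C)C(OC)OC | intermediate
5 | α-methoxy hydroperoxide | COC(=O)C[C@H]1C[C@H](C(C)(OC)OO)CC(=O)[C@]1(C)C(OC)OC | intermediate
6 | keto acetal ester | COC(=O)C[C@H]1CCCC(=O)[C@]1(C)C(OC)OC | intermediate
7 | C3=C4 enol triflate | COC(=O)C[C@H]1CCC=C(OS(=O)(=O)C(F)(F)F)[C@]1(C)C(OC)OC | intermediate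
8 | C3=C4(CH3) ester acetal | COC(=O)C[C@H]1CCC=C(C)[C@]1(C)C(OC)OC | intermediate
9 | Mannich base (C9 epimers) | COC(=O)C(CN(C)C)[C@H]1CCC=C(C)[C@]1(C)C(OC)OC | intermediate
10 | trimethylammonium iodide | COC(=O)C(C[N+](C)(C)C)[C@H]1CCC=C(C)[C@]1(C)C(OC)OC.[I-] | intermediate
11 | acrylate acetal | COC(=O)C(=C)[C@H]1CCC=C(C)[C@]1(C)C(OC)OC | intermediate
12 | aldehyde acrylate | COC(=O)C(=C)[C@H]1CCC=C(C)[C@]1(C)C=O | intermediate
13 | 4-methoxyphenol | COc1ccc(O)cc1 | starting material
14 | allyl bromide | C=CCBr | starting material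
15 | allyl 4-methoxyphenyl ether | C=CCOc1ccc(OC)cc1 | intermediate
16 | (Z)-[3-(4-methoxyphenoxy)allyl]diisopinocampheylborane | COc1ccc(O/C=C\CB([C@@H]2C[C@@H]3C[C@H]([C@H]2C)C3(C)C)[C@@H]2C[C@@H]3C[C@H]([C@H]2C)C3(C)C)cc1 | intermediate
17 | O6 diisopinocampheylborinate | C=C[C@@H](Oc2ccc(OC)cc2)[C@H](OB([C@@H]2C[C@@H]3C[C@H]([C@H]2C)C3(C)C)[C@@H]2C[C@@H]3C[C@H]([C@H]2C)C3(C)C)[C@@]1(C)C(C)=CCC[C@@H]1C(=C)C(=O)OC | intermediate
18 | syn homoallylic alcohol (6R,7R) | C=C[C@@H](Oc2ccc(OC)cc2)[C@H](O)[C@@]1(C)C(C)=CCC[C@@H]1C(=C)C(=O)OC | intermediate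
19 | 6-O-TBS ether | C=C[C@@H](Oc2ccc(OC)cc2)[C@H](O[Si](C)(C)C(C)(C)C)[C@@]1(C)C(C)=CCC[C@@H]1C(=C)C(=O)OC | intermediate
20 | ring-A keto-acrylate (key-step precursor) | CC(=O)[C@@H](Oc2ccc(OC)cc2)[C@H](O[Si](C)(C)C(C)(C)C)[C@@]1(C)C(C)=CCC[C@@H]1C(=C)C(=O)OC | intermediate
21 | copper ester enolate (phosphine omitted) | CC(=O)[C@@H](Oc2ccc(OC)cc2)[C@H](O[Si](C)(C)C(C)(C)C)[C@@]1(C)C(C)=CCC[C@@H]1C(C)=C(OC)O[Cu] | intermediate
22 | copper aldolate (phosphine omitted) | CC(C)(C)[Si](C)(C)O[C@H]1[C@H](Oc3ccc(OC)cc3)[C@](C)(O[Cu])[C@](C)(C(=O)OC)[C@H]2CCC=C(C)[C@]12C | intermediate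
23 | decalin β-hydroxy ester (key-step product) | CC(C)(C)[Si](C)(C)O[C@H]1[C@H](Oc3ccc(OC)cc3)[C@](C)(O)[C@](C)(C(=O)OC)[C@H]2CCC=C(C)[C@]12C | intermediate
24 | 8-O-TES ester | CC(C)(C)[Si](C)(C)O[C@H]1[C@H](Oc3ccc(OC)cc3)[C@](C)(O[Si](CC)(CC)CC)[C@](C)(C(=O)OC)[C@H]2CCC=C(C)[C@]12C | intermediate
25 | C11 primary alcohol | CC(C)(C)[Si](C)(C)O[C@H]1[C@H](Oc3ccc(OC)cc3)[C@](C)(O[Si](CC)(CC)CC)[C@](C)(CO)[C@H]2CCC=C(C)[C@]12C | intermediate
26 | C11 aldehyde | CC(C)(C)[Si](C)(C)O[C@H]1[C@H](Oc3ccc(OC)cc3)[C@](C)(O[Si](CC)(CC)CC)[C@](C)(C=O)[C@H]2CCC=C(C)[C@]12C | intermediate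
27 | C11=C12 vinyl decalin | CC(C)(C)[Si](C)(C)O[C@H]1[C@H](Oc3ccc(OC)cc3)[C@](C)(O[Si](CC)(CC)CC)[C@](C)(C=C)[C@H]2CCC=C(C)[C@]12C | intermediate
28 | 4-bromofuran-2(5H)-one | O=C1C=C(Br)CO1 | starting material
29 | protected dienyl butenolide | CC(C)(C)[Si](C)(C)O[C@H]1[C@H](Oc3ccc(OC)cc3)[C@](C)(O[Si](CC)(CC)CC)[C@](C)(/C=C/C3=CC(=O)OC3)[C@H]2CCC=C(C)[C@]12C | intermediate
30 | 7β-alcohol | CC(C)(C)[Si](C)(C)O[C@H]1[C@H](O)[C@](C)(O[Si](CC)(CC)CC)[C@](C)(/C=C/C3=CC(=O)OC3)[C@H]2CCC=C(C)[C@]12C | intermediate
31 | 7β-isobutyrate | CC(C)(C)[Si](C)(C)O[C@H]1[C@H](OC(=O)C(C)C)[C@](C)(O[Si](CC)(CC)CC)[C@](C)(/C=C/C3=CC(=O)OC3)[C@H]2CCC=C(C)[C@]12C | intermediate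
32 | 6α,8β-diol 7β-isobutyrate | O[C@H]1[C@H](OC(=O)C(C)C)[C@](C)(O)[C@](C)(/C=C/C3=CC(=O)OC3)[C@H]2CCC=C(C)[C@]12C | intermediate
33 | CNP0207114.1 | CC(=O)O[C@H]1[C@H](OC(=O)C(C)C)[C@](C)(O)[C@](C)(/C=C/C2=CC(=O)OC2)[C@H]2CCC=C(C)[C@]12C | target

Total step count: 22. Longest linear sequence: 21 (steps 1–8 and 10–22, from (S)-carvone).

**Steps most likely to fail**

**Step 13.**
- *Risks:* proton transfer to the enolate before C–C bond formation (plain conjugate reduction), poor facial selectivity at the ketone, and enolisation at C7 followed by loss of the C6 silyloxy group.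
- *Fallback:* enolate formation and ring closure are separated, and the closed metal-bridged transition state is replaced by an open one. Starting from 20, 1,4-hydrosilylation of the acrylate (Et3SiH, RhCl(PPh3)3, toluene, 50 °C) should give the triethylsilyl ketene acetal F1.
- *Return to the route:* an intramolecular Mukaiyama aldol addition to the C8 ketone (Tf2NH 5 mol %, CH2Cl2, −78 °C) with silyl transfer to O8 then leads directly to 24. The same A(1,3) and Felkin–Anh elements operate, and step 14 is no longer needed.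

**Step 10.**
- *Risks:* slow addition of the bulky borane to the neopentyl aldehyde, erosion of reagent control by C5, and lactonisation of the freed alcohol onto C11.
- *Fallback:* an Evans syn-glycolate aldol replaces the allylborane, starting from 12. (S)-4-Benzyloxazolidin-2-one is acylated (n-BuLi, (4-methoxyphenoxy)acetyl chloride) to the imide F2. Its dibutylboron (Z)-enolate (Bu2BOTf, Et3N, CH2Cl2, −78 °C) adds to 12 to give the syn adduct F3 with the same 6R and 7β-OAr configuration.
- *Return to the route:* TBSOTf gives the silyl ether F4. NaBH4 in wet THF removes the auxiliary, which is reduced much faster than the acrylate, and gives the primary alcohol F5. Dess–Martin oxidation gives the aldehyde F6, and non-basic methylenation (Zn, CH2I2, TiCl4) rejoins the route at 19.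

**Step 18.**
- *Risks:* slow insertion next to quaternary C9, base-induced decomposition of the bromobutenolide, and loss of active palladium.
- *Fallback:* the polarity of the coupling is changed and step 17 is bypassed, starting from 26. Takai olefination (CrCl2, CHI3, THF) should give the (E)-vinyl iodide F7. Separately, 28 is stannylated ((Bu3Sn)2, Pd(PPh3)4, toluene, reflux) to the stannyl butenolide F8.
- *Return to the route:* Stille coupling of F7 with F8 (Pd2(dba)3, AsPh3, CuI, DMF, rt) rejoins the route at 29.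

**Further compounds**
F1 | step 13 | triethylsilyl ketene acetal of 20 | CC(=O)[C@@H](Oc2ccc(OC)cc2)[C@H](O[Si](C)(C)C(C)(C)C)[C@@]1(C)C(C)=CCC[C@@H]1C(C)=C(OC)O[Si](CC)(CC)CC
F2 | step 10 | (S)-4-benzyl-3-[(4-methoxyphenoxy)acetyl]oxazolidin-2-one | COc1ccc(OCC(=O)N2[C@@H](Cc3ccccc3)COC2=O)cc1
F3 | step 10 | syn glycolate aldol adduct | O=C(N2C(=O)OC[C@@H]2Cc3ccccc3)[C@@H](Oc4ccc(OC)cc4)[C@H](O)[C@@]1(C)C(C)=CCC[C@@H]1C(=C)C(=O)OC
F4 | step 10 | 6-O-TBS ether of the adduct | O=C(N2C(=O)OC[C@@H]2Cc3ccccc3)[C@@H](Oc4ccc(OC)cc4)[C@H](O[Si](C)(C)C(C)(C)C)[C@@]1(C)C(C)=CCC[C@@H]1C(=C)C(=O)OC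
F5 | step 10 | C8 primary alcohol | OC[C@@H](Oc4ccc(OC)cc4)[C@H](O[Si](C)(C)C(C)(C)C)[C@@]1(C)C(C)=CCC[C@@H]1C(=C)C(=O)OC
F6 | step 10 | C8 aldehyde | O=C[C@@H](Oc4ccc(OC)cc4)[C@H](O[Si](C)(C)C(C)(C)C)[C@@]1(C)C(C)=CCC[C@@H]1C(=C)C(=O)OC
F7 | step 18 | (E)-C11=C12 vinyl iodide | CC(C)(C)[Si](C)(C)O[C@H]1[C@H](Oc3ccc(OC)cc3)[C@](C)(O[Si](CC)(CC)CC)[C@](C)(/C=C/I)[C@H]2CCC=C(C)[C@]12C
F8 | step 18 | 4-(tributylstannyl)furan-2(5H)-one | CCCC[Sn](CCCC)(CCCC)C1=CC(=O)OC1
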